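The dihydro-1,4-dioxine ring is disconnected at the bond between the benzylic oxygen (on the carbon carrying the catechol ring) and the benzo carbon that sits ortho to the other ring oxygen and next to an aromatic CH. That bond is formed last in the ring by a copper-catalysed intramolecular O-arylation of a threo (1R,2R) 1-aryl-2-(2,4-dibromo-6-methoxyphenoxy)propanol, whose two stereocentres come from one Evans glycolate syn-aldol. The closure exploits the ortho relationship of the aryl ether oxygen and a C–Br bond on the future benzo ring: the tethered benzylic alkoxide reaches only that bromide, so the para bromide survives and later accepts the propenal chain by a Heck reaction.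

Key step: step 6

Remark: the target is read as the trans-(2R,3R) dihydrobenzodioxine. Because neither C–O bond at the two stereocentres is broken in the ring closure, this corresponds to the threo (1R,2R) open-chain alcohol.

Step 1
Reactants: 1 3,4-dihydroxy-5-methoxybenzaldehyde
Product: 2 3-methoxy-4,5-bis(methoxymethoxy)benzaldehyde
Conditions: MOMCl, iPr2NEt, CH2Cl2, 0 °C to rt
Reagents that add atoms: chloromethyl methyl ether (MOMCl) COCCl
Why: Double O-alkylation of the catechol (acetal-type phenol protection) should give two MOM ethers that tolerate the boron aldol, hydride, carbonate bases and the copper and palladium steps and fall off in the final acid treatment.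

Step 2
Reactants: 3 2,4-dibromo-6-methoxyphenol; 4 (S)-4-benzyl-3-(chloroacetyl)oxazolidin-2-one
Product: 5 (S)-4-benzyl-3-[(2,4-dibromo-6-methoxyphenoxy)acetyl]oxazolidin-2-one
Conditions: K2CO3, NaI (cat.), acetone, 50 °C
Reagents that add atoms: none
Why: Williamson ether synthesis with Finkelstein assistance, in which the acidic, weakly basic dibromophenoxide should displace the activated α-halide faster than it attacks the imide carbonyl, so that the aryloxyacetyl unit arrives with the auxiliary already in place.

Step 3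
Reactants: 5 (S)-4-benzyl-3-[(2,4-dibromo-6-methoxyphenoxy)acetyl]oxazolidin-2-one; 2 3-methoxy-4,5-bis(methoxymethoxy)benzaldehyde
Product: 7 (4S)-4-benzyl-3-[(2S,3R)-2-(2,4-dibromo-6-methoxyphenoxy)-3-hydroxy-3-[3-methoxy-4,5-bis(methoxymethoxy)phenyl]propanoyl]oxazolidin-2-one, via Z-dibutylboron enolate 6 (not isolated)
Conditions: Bu2BOTf, iPr2NEt, CH2Cl2, −78 to 0 °C; then 2, −78 to 0 °C; pH 7 buffer, MeOH, H2O2, 0 °C
Reagents that add atoms: none
Why: Evans boron glycolate syn-aldol, in which soft enolisation gives the Z-enolate (aryloxy cis to O–B) that reacts through a Zimmerman–Traxler chair on the face away from the benzyl group of the (S)-auxiliary, setting C2 (S) and C3 (R) together in the syn (threo) relationship of aryloxy and hydroxyl.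

Step 4
Reactants: 7 (4S)-4-benzyl-3-[(2S,3R)-2-(2,4-dibromo-6-methoxyphenoxy)-3-hydroxy-3-[3-methoxy-4,5-bis(methoxymethoxy)phenyl]propanoyl]oxazolidin-2-one
Product: 8 (1R,2R)-2-(2,4-dibromo-6-methoxyphenoxy)-1-[3-methoxy-4,5-bis(methoxymethoxy)phenyl]propane-1,3-diol
Conditions: LiBH4, MeOH (1 equiv), THF, 0 °C
Reagents that add atoms: none
Why: Reductive cleavage of the N-acyloxazolidinone by LiBH4 should give the primary alcohol without touching either stereocentre, the aryl bromides or the MOM ethers, the descriptor at the aryloxy carbon changing from S to R only through the change in substituent priority.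

Step 5
Reactants: 8 (1R,2R)-2-(2,4-dibromo-6-methoxyphenoxy)-1-[3-methoxy-4,5-bis(methoxymethoxy)phenyl]propane-1,3-diol
Product: 9 (1R,2R)-3-{[tert-butyl(dimethyl)silyl]oxy}-2-(2,4-dibromo-6-methoxyphenoxy)-1-[3-methoxy-4,5-bis(methoxymethoxy)phenyl]propan-1-ol
Conditions: TBSCl (1.05 equiv), imidazole, CH2Cl2, 0 °C
Reagents that add atoms: tert-butyldimethylsilyl chloride (TBSCl) CC(C)(C)[Si](C)(C)Cl
Why: Sterically controlled silylation should take the primary hydroxyl in preference to the hindered secondary benzylic one, leaving only the benzylic OH free for the ring closure.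

Step 6
Reactants: 9 (1R,2R)-3-{[tert-butyl(dimethyl)silyl]oxy}-2-(2,4-dibromo-6-methoxyphenoxy)-1-[3-methoxy-4,5-bis(methoxymethoxy)phenyl]propan-1-ol
Product: 10 tert-butyl({(2R,3R)-6-bromo-8-methoxy-3-[3-methoxy-4,5-bis(methoxymethoxy)phenyl]-2,3-dihydro-1,4-benzodioxin-2-yl}methoxy)dimethylsilane
Conditions: CuI (10 mol %), 3,4,7,8-tetramethyl-1,10-phenanthroline (20 mol %), Cs2CO3, toluene, 110 °C, argon
Reagents that add atoms: none
Why: Cs2CO3 and the phenanthroline-ligated monovalent copper should convert the only free hydroxyl (benzylic) into a copper alkoxide, which activates the C–Br bond ortho to the aryl ether oxygen through a seven-membered trivalent copper aryl alkoxide and closes the ring by C–O reductive elimination. The closest known reaction type is the intramolecular Ullmann-type etherification (copper-catalysed O-arylation) of 2-(2-halophenoxy) alcohols to 2,3-dihydro-1,4-benzodioxines. The dioxane ring closes in a 6-exo mode, the alkoxide oxygen attacking the sp2 carbon whose bromide leaves outside the new ring. No stereocentre is formed, because the C–O bonds at both stereocentres stay intact, so the threo (1R,2R) alcohol should give the trans (2R,3R) ring with the aryl and silyloxymethyl groups both equatorial. The step needs site selection between two C–Br bonds and between two hydroxyls; the first is secured by the tether, since copper is delivered by the alkoxide and the para bromide could only react intermolecularly with a hindered secondary alkoxide, and the second by the TBS ether on the primary hydroxyl, which also shuts off a seven-membered closure.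

Step 7
Reactants: 10 tert-butyl({(2R,3R)-6-bromo-8-methoxy-3-[3-methoxy-4,5-bis(methoxymethoxy)phenyl]-2,3-dihydro-1,4-benzodioxin-2-yl}methoxy)dimethylsilane; 11 acrolein diethyl acetal (3,3-diethoxyprop-1-ene)
Product: 14 (2E)-3-[(2R,3R)-3-(3,4-dihydroxy-5-methoxyphenyl)-2-(hydroxymethyl)-8-methoxy-2,3-dihydro-1,4-benzodioxin-6-yl]prop-2-enal, via diethyl acetal 12 (not isolated), via protected enal 13 (not isolated)
Conditions: Pd(OAc)2 (5 mol %), nBu4NOAc, K2CO3, KCl, DMF, 90 °C; then 3 M aq HCl, THF, 40 °C
Reagents that add atoms: water O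
Why: A Mizoroki–Heck reaction under Jeffery-type conditions should couple the remaining aryl bromide with the acetal by syn insertion and syn β-hydride elimination towards the benzylic hydrogen to give the E-cinnamyl acetal, and the aqueous acid should then hydrolyse the acetal to the E-enal and cleave the TBS and both MOM ethers, the trans ring being the thermodynamic diastereomer should the benzylic aryl ether open reversibly.

Compound list
1 | 3,4-dihydroxy-5-methoxybenzaldehyde | COc1cc(C=O)cc(O)c1O | starting material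
2 | 3-methoxy-4,5-bis(methoxymethoxy)benzaldehyde | COc1cc(C=O)cc(OCOC)c1OCOC | intermediate
3 | 2,4-dibromo-6-methoxyphenol | COc1cc(Br)cc(Br)c1O | starting material
4 | (S)-4-benzyl-3-(chloroacetyl)oxazolidin-2-one | O=C(CCl)N1[C@@H](Cc2ccccc2)COC1=O | starting material
5 | (S)-4-benzyl-3-[(2,4-dibromo-6-methoxyphenoxy)acetyl]oxazolidin-2-one | COc1cc(Br)cc(Br)c1OCC(=O)N1[C@@H](Cc2ccccc2)COC1=O | intermediate
6 | Z-dibutylboron enolate of 5 (aryloxy cis to O–B) | COc1cc(Br)cc(Br)c1O/C=C(\OB(CCCC)CCCC)N1[C@@H](Cc2ccccc2)COC1=O | intermediate (not isolated)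
7 | (4S)-4-benzyl-3-[(2S,3R)-2-(2,4-dibromo-6-methoxyphenoxy)-3-hydroxy-3-[3-methoxy-4,5-bis(methoxymethoxy)phenyl]propanoyl]oxazolidin-2-one | COc1cc([C@@H](O)[C@H](Oc2c(Br)cc(Br)cc2OC)C(=O)N2[C@@H](Cc3ccccc3)COC2=O)cc(OCOC)c1OCOC | intermediate
8 | (1R,2R)-2-(2,4-dibromo-6-methoxyphenoxy)-1-[3-methoxy-4,5-bis(methoxymethoxy)phenyl]propane-1,3-diol | COc1cc([C@@H](O)[C@H](Oc2c(Br)cc(Br)cc2OC)CO)cc(OCOC)c1OCOC | intermediate
9 | (1R,2R)-3-{[tert-butyl(dimethyl)silyl]oxy}-2-(2,4-dibromo-6-methoxyphenoxy)-1-[3-methoxy-4,5-bis(methoxymethoxy)phenyl]propan-1-ol | COc1cc([C@@H](O)[C@H](Oc2c(Br)cc(Br)cc2OC)CO[Si](C)(C)C(C)(C)C)cc(OCOC)c1OCOC | intermediate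
10 | tert-butyl({(2R,3R)-6-bromo-8-methoxy-3-[3-methoxy-4,5-bis(methoxymethoxy)phenyl]-2,3-dihydro-1,4-benzodioxin-2-yl}methoxy)dimethylsilane (trans; ring locants as in the target name, O1 on the carbon next to C–OMe) | COc1cc([C@H]2Oc3cc(Br)cc(OC)c3O[C@@H]2CO[Si](C)(C)C(C)(C)C)cc(OCOC)c1OCOC | intermediate
11 | acrolein diethyl acetal (3,3-diethoxyprop-1-ene) | C=CC(OCC)OCC | starting material
12 | compound 10 with an (E)-3,3-diethoxyprop-1-enyl group in place of bromine | COc1cc([C@H]2Oc3cc(/C=C/C(OCC)OCC)cc(OC)c3O[C@@H]2CO[Si](C)(C)C(C)(C)C)cc(OCOC)c1OCOC | intermediate (not isolated)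
13 | (2E)-3-[(2R,3R)-2-({[tert-butyl(dimethyl)silyl]oxy}methyl)-8-methoxy-3-[3-methoxy-4,5-bis(methoxymethoxy)phenyl]-2,3-dihydro-1,4-benzodioxin-6-yl]prop-2-enal | COc1cc([C@H]2Oc3cc(/C=C/C=O)cc(OC)c3O[C@@H]2CO[Si](C)(C)C(C)(C)C)cc(OCOC)c1OCOC | intermediate (not isolated)
14 | (2E)-3-[(2R,3R)-3-(3,4-dihydroxy-5-methoxyphenyl)-2-(hydroxymethyl)-8-methoxy-2,3-dihydro-1,4-benzodioxin-6-yl]prop-2-enal | COc1cc([C@H]2Oc3cc(/C=C/C=O)cc(OC)c3O[C@@H]2CO)cc(O)c1O | target

Total step count: 7. Longest linear sequence: 6 steps (steps 2 to 7).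

Steps most likely to fail

Step 6. Activation of the hindered C–Br bond at copper may be slow. Hydrodebromination, oxidation of the benzylic alcohol, expulsion of the dibromophenoxide by the neighbouring alkoxide (epoxide formation), or silyl migration followed by seven-membered closure could then compete. The fallback sets out from 4 and 2 and returns at 10. It differentiates the two halogens by kind and closes the ring on palladium, where oxidative addition comes first and chooses C–I over C–Br. Commercial 4-bromo-2-methoxyphenol would be iodinated ortho to the hydroxyl (NIS, cat. TsOH, MeCN) to 4-bromo-2-iodo-6-methoxyphenol F1, which is alkylated with 4 as in step 2 to the imide F2. Enolisation to the boron enolate F3 and aldol addition to 2 as in step 3 should give the adduct F4, LiBH4 the diol F5 and TBSCl the silyl ether F6. Pd(OAc)2, 2-(di-tert-butylphosphino)-1,1'-binaphthyl, Cs2CO3, toluene, 70 °C (Buchwald-type intramolecular C–O coupling) should then close the ring at the iodide and give 10 with the bromide intact.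

Step 7. β-Hydride elimination may run towards the acetal carbon (a saturated ester after hydrolysis). Oxidative addition of the electron-rich bromide may be slow. The free catechol may condense with the enal during the prolonged acid stage. The fallback sets out from 10 and returns at 13. Bromine–lithium exchange (nBuLi, THF, −78 °C) would give the aryllithium F7, DMF the aryl aldehyde F8, and Wittig olefination with Ph3P=CHCHO (toluene, 80 °C) the protected E-enal 13, now isolated. A separate mild acid treatment (HCl, THF–H2O, rt to 40 °C) would then give 14.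

Step 3. Enolisation or addition may be sluggish with the 2,6-disubstituted aryloxy group next to the enolate. Retro-aldol cleavage on work-up and erosion of the syn selectivity are also possible. The fallback sets out from 3 and 2 and returns at 8. It sets the stereocentres by a catalytic reduction with dynamic kinetic resolution instead of an auxiliary. 3 would be alkylated with methyl bromoacetate (K2CO3, acetone) to the ester F9. Its lithium enolate F10 (LDA, THF, −78 °C) adds to 2 to give the β-hydroxy ester F11 as a racemic diastereomer mixture, and Dess–Martin oxidation gives the configurationally labile β-keto ester F12. Asymmetric transfer hydrogenation with dynamic kinetic resolution (RuCl[(S,S)-TsDPEN](p-cymene), HCO2H/Et3N), a known route to syn α-alkoxy β-hydroxy esters, should give the (2S,3R) syn ester F13. The catalyst enantiomer is chosen by analogy with aryl ketone reductions and would have to be confirmed. LiBH4 would reduce F13 to the diol 8.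

Further compounds
F1 | step 6 | 4-bromo-2-iodo-6-methoxyphenol | COc1cc(Br)cc(I)c1O
F2 | step 6 | (S)-4-benzyl-3-[(4-bromo-2-iodo-6-methoxyphenoxy)acetyl]oxazolidin-2-one | COc1cc(Br)cc(I)c1OCC(=O)N1[C@@H](Cc2ccccc2)COC1=O
F3 | step 6 | Z-dibutylboron enolate of F2 | COc1cc(Br)cc(I)c1O/C=C(\OB(CCCC)CCCC)N1[C@@H](Cc2ccccc2)COC1=O
F4 | step 6 | (4S)-4-benzyl-3-[(2S,3R)-2-(4-bromo-2-iodo-6-methoxyphenoxy)-3-hydroxy-3-[3-methoxy-4,5-bis(methoxymethoxy)phenyl]propanoyl]oxazolidin-2-one | COc1cc([C@@H](O)[C@H](Oc2c(I)cc(Br)cc2OC)C(=O)N2[C@@H](Cc3ccccc3)COC2=O)cc(OCOC)c1OCOC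
F5 | step 6 | (1R,2R)-2-(4-bromo-2-iodo-6-methoxyphenoxy)-1-[3-methoxy-4,5-bis(methoxymethoxy)phenyl]propane-1,3-diol | COc1cc([C@@H](O)[C@H](Oc2c(I)cc(Br)cc2OC)CO)cc(OCOC)c1OCOC
F6 | step 6 | (1R,2R)-2-(4-bromo-2-iodo-6-methoxyphenoxy)-3-{[tert-butyl(dimethyl)silyl]oxy}-1-[3-methoxy-4,5-bis(methoxymethoxy)phenyl]propan-1-ol | COc1cc([C@@H](O)[C@H](Oc2c(I)cc(Br)cc2OC)CO[Si](C)(C)C(C)(C)C)cc(OCOC)c1OCOC
F7 | step 7 | aryllithium from 10 (lithium in place of bromine) | COc1cc([C@H]2Oc3cc([Li])cc(OC)c3O[C@@H]2CO[Si](C)(C)C(C)(C)C)cc(OCOC)c1OCOC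
F8 | step 7 | aryl aldehyde from 10 (formyl in place of bromine, 2R,3R) | COc1cc([C@H]2Oc3cc(C=O)cc(OC)c3O[C@@H]2CO[Si](C)(C)C(C)(C)C)cc(OCOC)c1OCOC
F9 | step 3 | methyl (2,4-dibromo-6-methoxyphenoxy)acetate | COC(=O)COc1c(Br)cc(Br)cc1OC
F10 | step 3 | lithium enolate of F9 | COC(O[Li])=COc1c(Br)cc(Br)cc1OC
F11 | step 3 | methyl 2-(2,4-dibromo-6-methoxyphenoxy)-3-hydroxy-3-[3-methoxy-4,5-bis(methoxymethoxy)phenyl]propanoate (racemic diastereomer mixture) | COc1cc(C(O)C(Oc2c(Br)cc(Br)cc2OC)C(=O)OC)cc(OCOC)c1OCOC
F12 | step 3 | methyl 2-(2,4-dibromo-6-methoxyphenoxy)-3-[3-methoxy-4,5-bis(methoxymethoxy)phenyl]-3-oxopropanoate (racemic, labile) | COc1cc(C(=O)C(Oc2c(Br)cc(Br)cc2OC)C(=O)OC)cc(OCOC)c1OCOC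
F13 | step 3 | methyl (2S,3R)-2-(2,4-dibromo-6-methoxyphenoxy)-3-hydroxy-3-[3-methoxy-4,5-bis(methoxymethoxy)phenyl]propanoate | COc1cc([C@@H](O)[C@H](Oc2c(Br)cc(Br)cc2OC)C(=O)OC)cc(OCOC)c1OCOC
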